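**Plan**
1. Quinone ring numbering: C1(=O)–C2(OAr)=C3(OMe)–C4(=O)–C5(prenyl)=C6(prenyl). The retrosynthesis cuts, in order: the two O–Si bonds; the C5–C6 bond of the quinone ring, giving an acyclic (Z)-2-ene-1,4-dione whose ketone α-carbons are C5 and C6; then, after C1 and C4 are rejoined as a cyclobutene-1,2-diol, the C1–C6 and C4–C5 bonds (two homoprenyl carbanions) and the two vinylic C–O bonds of a squarate.
2. Enabling feature: C5 and C6 are the α-carbons of the ring carbonyls C4 and C1 and carry identical prenyl groups. The four oxygen-bearing ring carbons C1–C4 are contiguous, so they map onto the four carbons of squaric acid with C2=C3 as its ring double bond.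
3. Forward: the benzoate ring is bought. A four-membered squarate ring carries C1–C4 as a temporary ring and is opened by glycol cleavage. The six-membered ring is then closed by oxidative coupling of C5 with C6, directly at the quinone oxidation level, and the phenols are unmasked last.
4. Stereochemistry: the target has no stereocentre. The one geometric requirement, a Z C2=C3 bond that holds the two acyl arms cis for ring closure, is inherited from the cyclobutene.

Key step: step 5

Remark: 3,4-dichlorocyclobut-3-ene-1,2-dione (3) and 5-bromo-2-methylpent-2-ene (6) are taken as purchased materials.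

Step 1
Reactants: 1 methyl 2,4,6-trihydroxybenzoate
Product: 2 methyl 2,4-bis[(tert-butyldimethylsilyl)oxy]-6-hydroxybenzoate
Conditions: TBSCl (2.1 equiv), imidazole, DMF, 0 °C → rt
Reagents that add atoms: tert-butyldimethylsilyl chloride (TBSCl), CC(C)(C)[Si](C)(C)Cl
Why: Selective silyl ether formation: the para hydroxyl and one of the two equivalent ortho hydroxyls should silylate readily, whereas the last ortho hydroxyl is held in a hydrogen bond to the ester carbonyl and should stay free.

Step 2
Reactants: 3 3,4-dichlorocyclobut-3-ene-1,2-dione (squaryl dichloride); 2 methyl 2,4-bis[(tert-butyldimethylsilyl)oxy]-6-hydroxybenzoate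
Product: 5 methyl 2,4-bis[(tert-butyldimethylsilyl)oxy]-6-[(2-methoxy-3,4-dioxocyclobut-1-en-1-yl)oxy]benzoate (aryl methyl squarate), via 3-chloro-4-methoxycyclobut-3-ene-1,2-dione 4 (not isolated)
Conditions: MeOH (1.0 equiv), CH2Cl2, −40 → 0 °C; then 2, iPr2NEt (2.2 equiv), −40 °C → rt
Reagents that add atoms: methanol, CO
Why: Stepwise nucleophilic vinylic substitution (addition–elimination) on a double vinylogous acid chloride: the first chloride is displaced by methanol, the methoxy donor then slows the second displacement, and the remaining chloride (a better leaving group than methoxide) should be replaced by the phenoxide of 2.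

Step 3
Reactants: 5 aryl methyl squarate; 6 5-bromo-2-methylpent-2-ene
Product: 8 methyl 2,4-bis[(tert-butyldimethylsilyl)oxy]-6-{[3,4-dihydroxy-2-methoxy-3,4-bis(4-methylpent-3-en-1-yl)cyclobut-1-en-1-yl]oxy}benzoate (cis/trans mixture of racemic diols), via (4-methylpent-3-en-1-yl)lithium 7 (not isolated)
Conditions: 6 (2.3 equiv), Li (1% Na), Et2O, −10 °C; then 5, THF, −78 °C; sat. aq. NH4Cl, −78 °C
Reagents that add atoms: none
Why: Double 1,2-addition of an organolithium to the two ring carbonyls of a squarate diester should be faster at −78 °C than attack on the doubly ortho-substituted benzoate; the same nucleophile is used twice, so regiochemistry is moot, the two carbinol stereocentres are uncontrolled and are destroyed in step 4, and the cold quench should forestall the charge-accelerated ring opening of the dialkoxide.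

Step 4
Reactants: 8 cyclobutene-1,2-diol
Product: 9 methyl 2,4-bis[(tert-butyldimethylsilyl)oxy]-6-{[(7Z)-7-methoxy-2,13-dimethyl-6,9-dioxotetradeca-2,7,12-trien-8-yl]oxy}benzoate
Conditions: Pb(OAc)4 (1.1 equiv), pyridine, CH2Cl2, −20 °C, dark
Reagents that add atoms: none
Why: Criegee glycol cleavage should break the strained bond between the two carbinol carbons of either diastereomer and release both ketones, while the ring C=C bond, which is never touched, keeps the two acyl arms cis and so should deliver the enedione as the Z isomer only.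

Step 5
Reactants: 9 (Z)-enedione
Product: 13 methyl 2,4-bis[(tert-butyldimethylsilyl)oxy]-6-{[2-methoxy-4,5-bis(3-methylbut-2-en-1-yl)-3,6-dioxocyclohexa-1,4-dien-1-yl]oxy}benzoate (bis-silyl atrovirinone), via dilithium trienediolate 10 (not isolated), via cyclohex-2-ene-1,4-dione 11 (not isolated), via hydroquinone 12 (not isolated)
Conditions: LiN(SiMe3)2 (2.3 equiv), THF, −78 °C, 9 added slowly (0.01 M); CuCl2 (2.5 equiv), DMF, −78 → 0 °C; then O2 (1 atm), rt
Reagents that add atoms: none
Why: Proposed new method: slow addition of 9 to excess LiN(SiMe3)2 should remove one α-proton at C5 and one at C6 to give the cross-conjugated hexa-1,3,5-triene-2,5-diolate 10, in which the Z C2=C3 bond and five-membered chelation of each lithium between an enolate oxygen and its neighbouring ether oxygen (O4/OMe, O1/OAr) turn C5 and C6 toward each other; one-electron oxidation by divalent copper gives an α-keto radical at C5 that adds to the enolate carbon C6, a second oxidation of the resulting ketyl gives enedione 11, which enolises to hydroquinone 12 and is dehydrogenated to the quinone by the copper salts under O2. The closest known reaction type is the intramolecular oxidative coupling of diketone dienolates with CuCl2 or FeCl3 in DMF, which has joined saturated diketones but has not been applied to the bis-enolate of an enedione to reach an arene oxidation level in the same flask. The six-membered ring closes in the 6-endo-trig mode of the C5 radical on the C6=C1 enolate, and a thermal disrotatory 6π electrocyclisation of 10 followed by the same two-electron oxidation would also end at 11, so both conceivable pathways converge. The two sp3 centres formed at C5 and C6 are transient and are erased on enolisation, so no stereocontrol is required. The step needs C–C coupling between C5 and C6 in preference to the five-membered aldol closure of a mono-enolate, to O–C coupling and to coupling between molecules; this is secured by inverse addition at −78 °C (both ketones are enolates before either can serve as an electrophile), by the cis arrangement of the acyl arms fixed by the former cyclobutene and by high dilution.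

Step 6
Reactants: 13 bis-silyl atrovirinone
Product: 14 atrovirinone, methyl 2,4-dihydroxy-6-{[2-methoxy-4,5-bis(3-methylbut-2-en-1-yl)-3,6-dioxocyclohexa-1,4-dien-1-yl]oxy}benzoate
Conditions: Bu4NF (2.2 equiv), AcOH (2.5 equiv), THF, 0 °C
Reagents that add atoms: none
Why: Fluoride-mediated desilylation of aryl silyl ethers should be fast at 0 °C, and the acetic acid buffer keeps the liberated phenols protonated so that the quinone and its aryl ether link are not exposed to phenoxide or hydroxide.

**Compound list**
1 | methyl 2,4,6-trihydroxybenzoate | COC(=O)c1c(O)cc(O)cc1O | starting material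
2 | methyl 2,4-bis[(tert-butyldimethylsilyl)oxy]-6-hydroxybenzoate | COC(=O)c1c(O)cc(O[Si](C)(C)C(C)(C)C)cc1O[Si](C)(C)C(C)(C)C | intermediate
3 | 3,4-dichlorocyclobut-3-ene-1,2-dione (squaryl dichloride) | ClC1=C(Cl)C(=O)C1=O | starting material
4 | 3-chloro-4-methoxycyclobut-3-ene-1,2-dione | COC1=C(Cl)C(=O)C1=O | intermediate
5 | methyl 2,4-bis[(tert-butyldimethylsilyl)oxy]-6-[(2-methoxy-3,4-dioxocyclobut-1-en-1-yl)oxy]benzoate | COC1=C(Oc2cc(O[Si](C)(C)C(C)(C)C)cc(O[Si](C)(C)C(C)(C)C)c2C(=O)OC)C(=O)C1=O | intermediate
6 | 5-bromo-2-methylpent-2-ene | CC(C)=CCCBr | starting material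
7 | (4-methylpent-3-en-1-yl)lithium | [Li]CCC=C(C)C | intermediate
8 | methyl 2,4-bis[(tert-butyldimethylsilyl)oxy]-6-{[3,4-dihydroxy-2-methoxy-3,4-bis(4-methylpent-3-en-1-yl)cyclobut-1-en-1-yl]oxy}benzoate (cis/trans mixture, racemic) | COC1=C(Oc2cc(O[Si](C)(C)C(C)(C)C)cc(O[Si](C)(C)C(C)(C)C)c2C(=O)OC)C(O)(CCC=C(C)C)C1(O)CCC=C(C)C | intermediate
9 | methyl 2,4-bis[(tert-butyldimethylsilyl)oxy]-6-{[(7Z)-7-methoxy-2,13-dimethyl-6,9-dioxotetradeca-2,7,12-trien-8-yl]oxy}benzoate | COC(=O)c1c(O[Si](C)(C)C(C)(C)C)cc(O[Si](C)(C)C(C)(C)C)cc1O/C(C(=O)CCC=C(C)C)=C(\OC)C(=O)CCC=C(C)C | intermediate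
10 | dilithium bis-enolate of 9 (hexa-1,3,5-triene-2,5-diolate core, central double bond Z, enolate geometry not defined) | [Li+].[Li+].COC(=O)c1c(O[Si](C)(C)C(C)(C)C)cc(O[Si](C)(C)C(C)(C)C)cc1O/C(C([O-])=CCC=C(C)C)=C(\OC)C([O-])=CCC=C(C)C | intermediate
11 | methyl 2,4-bis[(tert-butyldimethylsilyl)oxy]-6-{[2-methoxy-4,5-bis(3-methylbut-2-en-1-yl)-3,6-dioxocyclohex-1-en-1-yl]oxy}benzoate (cis/trans mixture) | COC(=O)c1c(O[Si](C)(C)C(C)(C)C)cc(O[Si](C)(C)C(C)(C)C)cc1OC1=C(OC)C(=O)C(CC=C(C)C)C(CC=C(C)C)C1=O | intermediate
12 | methyl 2,4-bis[(tert-butyldimethylsilyl)oxy]-6-[2,5-dihydroxy-6-methoxy-3,4-bis(3-methylbut-2-en-1-yl)phenoxy]benzoate | COC(=O)c1c(O[Si](C)(C)C(C)(C)C)cc(O[Si](C)(C)C(C)(C)C)cc1Oc1c(OC)c(O)c(CC=C(C)C)c(CC=C(C)C)c1O | intermediate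
13 | methyl 2,4-bis[(tert-butyldimethylsilyl)oxy]-6-{[2-methoxy-4,5-bis(3-methylbut-2-en-1-yl)-3,6-dioxocyclohexa-1,4-dien-1-yl]oxy}benzoate | COC(=O)c1c(O[Si](C)(C)C(C)(C)C)cc(O[Si](C)(C)C(C)(C)C)cc1OC1=C(OC)C(=O)C(CC=C(C)C)=C(CC=C(C)C)C1=O | intermediate
14 | atrovirinone | COC(=O)c1c(O)cc(O)cc1OC1=C(OC)C(=O)C(CC=C(C)C)=C(CC=C(C)C)C1=O | target

**Step count**
Total steps: 6. Longest linear sequence: 6 steps (1 → 2 → 5 → 8 → 9 → 13 → 14).

**Steps most likely to fail**

Step 5 (the step that carries the label). The risks are incomplete double enolisation followed by aldol closure of a mono-enolate onto the second ketone, oxidative coupling between molecules, and chlorination or over-oxidation at the α-carbons. The fallback sets out from 9 and returns at 13, forming the same C5–C6 bond by a redox-neutral pericyclic closure that needs no enolate. Soft enolisation of 9 (Me3SiOTf, Et3N, CH2Cl2, 0 °C) would give the bis(trimethylsilyl enol ether) F1. This (Z)-hexatriene should undergo thermal disrotatory 6π electrocyclisation (toluene, 90 °C) to the 1,4-bis(silyloxy)cyclohexa-1,3-diene F2. Oxidation with (NH4)2Ce(NO3)6 and NaHCO3 in MeCN–H2O at 0 °C would take the silyl dienol ether through 11 and 12 to 13. Silyl enol ether formation, triene electrocyclisation and cerium-mediated oxidation of silyl enol ethers and hydroquinones are each known reaction types.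

Step 3. The organolithium may add to the aryloxy-bearing ring carbon with loss of the phenoxide, attack the benzoate, or the dialkoxide may open before the quench. The fallback sets out from 5, returns at 12 and needs only a single carbonyl addition, because C5 and C6 arrive already joined. The skipped enyne 2,9-dimethyldeca-2,7-dien-5-yne F3 would be made from BrMgC≡CMgBr and prenyl bromide (CuCl cat., THF). Syn-hydrozirconation and iodinolysis (Cp2Zr(H)Cl, THF; I2) would convert it into the (E)-alkenyl iodide F4. Iodine–lithium exchange (t-BuLi, Et2O, −78 °C) would give the alkenyllithium F5, which should add once to a ring carbonyl of 5 (THF, −78 °C) to give the 4-alkenyl-4-hydroxycyclobutenone F6; either regioisomer leads to the same product. Heating (toluene, 110 °C) should bring about the Moore rearrangement to hydroquinone 12, which is oxidised to 13 with O2 and catalytic CuCl as in step 5, or with Ag2O. Steps 3 to 5 are bypassed.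

Step 6. Under fluoride the freed phenoxide may add through its ortho carbon to the neighbouring methoxy-bearing quinone carbon (closure to a dibenzofuran with loss of methanol), or the quinonyl aryl ether may be cleaved by addition–elimination. The fallback sets out from 13 and returns at 14, removing the silyl groups at an oxidation level that is not electrophilic. Quinone 13 would be reduced to hydroquinone 12 (Na2S2O4, EtOAc–H2O). Both silyl ethers would then be cleaved under argon (Bu4NF, AcOH, THF) to give the tetraphenol F7. After acidic work-up its hydroquinone ring would be re-oxidised under neutral conditions (Ag2O, Et2O) to 14.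

**Further compounds**
F1 | step 5 | methyl 2,4-bis[(tert-butyldimethylsilyl)oxy]-6-{[(7Z)-7-methoxy-2,13-dimethyl-6,9-bis(trimethylsilyloxy)tetradeca-2,5,7,9,12-pentaen-8-yl]oxy}benzoate | COC(=O)c1c(O[Si](C)(C)C(C)(C)C)cc(O[Si](C)(C)C(C)(C)C)cc1O/C(C(O[Si](C)(C)C)=CCC=C(C)C)=C(\OC)C(O[Si](C)(C)C)=CCC=C(C)C
F2 | step 5 | methyl 2,4-bis[(tert-butyldimethylsilyl)oxy]-6-{[2-methoxy-4,5-bis(3-methylbut-2-en-1-yl)-3,6-bis(trimethylsilyloxy)cyclohexa-1,5-dien-1-yl]oxy}benzoate | COC(=O)c1c(O[Si](C)(C)C(C)(C)C)cc(O[Si](C)(C)C(C)(C)C)cc1OC1=C(O[Si](C)(C)C)C(CC=C(C)C)C(CC=C(C)C)C(O[Si](C)(C)C)=C1OC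
F3 | step 3 | 2,9-dimethyldeca-2,7-dien-5-yne | CC(C)=CCC#CCC=C(C)C
F4 | step 3 | (5E)-5-iodo-2,9-dimethyldeca-2,5,8-triene | CC(C)=CC/C=C(\CC=C(C)C)I
F5 | step 3 | [(5Z)-2,9-dimethyldeca-2,5,8-trien-5-yl]lithium | CC(C)=CC/C=C(\CC=C(C)C)[Li]
F6 | step 3 | methyl 2,4-bis[(tert-butyldimethylsilyl)oxy]-6-({3-[(5E)-2,9-dimethyldeca-2,5,8-trien-5-yl]-3-hydroxy-2-methoxy-4-oxocyclobut-1-en-1-yl}oxy)benzoate | COC1=C(Oc2cc(O[Si](C)(C)C(C)(C)C)cc(O[Si](C)(C)C(C)(C)C)c2C(=O)OC)C(=O)C1(O)/C(CC=C(C)C)=C/CC=C(C)C
F7 | step 6 | methyl 2-[2,5-dihydroxy-6-methoxy-3,4-bis(3-methylbut-2-en-1-yl)phenoxy]-4,6-dihydroxybenzoate | COC(=O)c1c(O)cc(O)cc1Oc1c(OC)c(O)c(CC=C(C)C)c(CC=C(C)C)c1O
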